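**Plan**

- Retrosynthesis: ring C (the hydroxyquinone) is cut last into the C8=C9 alkene of ring B, an acyl carbon (C14), a diazo carbon (C11) and the two carbons of an ynol ether (C12, C13). Earlier cuts are C8=C9 (metathesis), C10–C20 together with the lactone C–O bond (allylation and lactonisation), C4–CH3 and C5–C6 (two enolate alkylations).
- Forward order: ring A from a cyclohexenone ester, then the C19–O–C10 γ-lactone bridge, then ring B by ring-closing metathesis, then ring C by aromatic annulation, then oxidation to the quinone.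
- Enabling feature: the C8=C9 bond shared by ring B and ring C can serve as the vinyl arm of a vinylketene, and the adjacent C12–O / C13–isopropyl pair is a polarised siloxyalkyne. C14=O is the ketene carbonyl, and the free C11–H para to it is oxidised afterwards.
- Stereochemistry: C4 by ligand-controlled hydride delivery, relayed to C5 (trans alkylation) and back to C4 (methylation anti to the C5 chain). C10 by equatorial allylation, locked by lactonisation. C7 by catalyst-controlled SN2′ acetoxylation.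

Key step: step 13

Remark on the chemistry: the sense of induction of (R)-p-tol-BINAP in step 3 and of the (Rp,S)-configured cobalt oxazoline palladacycle in step 8 is assumed to be as drawn; if either is opposite, the mirror-image ligand or catalyst is used. Locants C1–C20 are icetexane locants.

**Route**

Step 1
Reactants: 1 cis-but-2-ene-1,4-diol
Product: 2 (2Z)-4-[(tert-butyldimethylsilyl)oxy]but-2-en-1-ol
Conditions: NaH (1.0 equiv), THF, 0 °C; t-BuMe2SiCl (1.0 equiv), rt
Reagents that add atoms: tert-butyldimethylsilyl chloride CC(C)(C)[Si](C)(C)Cl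
Why: Monodeprotonation of the symmetric diol gives a poorly soluble monoalkoxide that should be silylated once (statistical monosilylation of a diol), with no stereocentre formed and the Z alkene untouched.

Step 2
Reactants: 2 (2Z)-4-[(tert-butyldimethylsilyl)oxy]but-2-en-1-ol
Product: 3 (2Z)-1-bromo-4-[(tert-butyldimethylsilyl)oxy]but-2-ene
Conditions: CBr4, PPh3, CH2Cl2, 0 °C
Reagents that add atoms: carbon tetrabromide BrC(Br)(Br)Br
Why: The Appel reaction should convert the primary allylic alcohol into the bromide by SN2 displacement of the oxyphosphonium group at low temperature, without allylic transposition or Z/E isomerisation.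

Step 3
Reactants: 4 methyl 3-oxocyclohex-1-ene-1-carboxylate; 3 (2Z)-1-bromo-4-[(tert-butyldimethylsilyl)oxy]but-2-ene
Product: 6 methyl (1R,2S)-2-[(2Z)-4-[(tert-butyldimethylsilyl)oxy]but-2-en-1-yl]-3-oxocyclohexane-1-carboxylate, via silyl enol ether 5 (not isolated)
Conditions: CuCl, NaOt-Bu, (R)-p-tol-BINAP (5 mol % each), (EtO)2MeSiH, toluene, 0 °C; then 3, Bu4N[Ph3SiF2], CH2Cl2, rt
Reagents that add atoms: diethoxymethylsilane CCO[SiH](C)OCC (silyl group of 5 only)
Why: Ligated copper hydride should deliver hydride to the ring carbon β to the ketone (the stronger acceptor), which sets the ester-bearing stereocentre under ligand control and gives the regiodefined silyl enol ether 5, and fluoride then releases the enolate, which the allylic bromide should alkylate anti to the neighbouring ester to give the trans product (asymmetric conjugate reduction with in situ enolate alkylation).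

Step 4
Reactants: 6 methyl (1R,2S)-2-[(2Z)-4-[(tert-butyldimethylsilyl)oxy]but-2-en-1-yl]-3-oxocyclohexane-1-carboxylate
Product: 7 methyl (1R,2S)-3-[(tert-butyldimethylsilyl)oxy]-2-[(2Z)-4-[(tert-butyldimethylsilyl)oxy]but-2-en-1-yl]cyclohex-3-ene-1-carboxylate
Conditions: LiN(i-Pr)2, THF, −78 °C; t-BuMe2SiCl, DMPU, −78 → 0 °C
Reagents that add atoms: tert-butyldimethylsilyl chloride CC(C)(C)[Si](C)(C)Cl
Why: Kinetic deprotonation of the 2-substituted ketone should occur at the unhindered CH2 (C1) and O-silylation then masks the ketone as its less substituted silyl enol ether (regioselective kinetic enol silane formation), leaving both stereocentres untouched.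

Step 5
Reactants: 7 methyl (1R,2S)-3-[(tert-butyldimethylsilyl)oxy]-2-[(2Z)-4-[(tert-butyldimethylsilyl)oxy]but-2-en-1-yl]cyclohex-3-ene-1-carboxylate
Product: 9 methyl (1S,2S)-2-[(2Z)-4-hydroxybut-2-en-1-yl]-1-methyl-3-oxocyclohexane-1-carboxylate, via bis-silyl methyl ester 8 (not isolated)
Conditions: LiN(i-Pr)2, THF, −78 °C; MeI, −78 → −20 °C; then AcOH, Bu4NF, 0 °C → rt
Reagents that add atoms: iodomethane CI
Why: In the ester enolate the C5 side chain is flanked by two sp2 centres and should stand pseudoaxial to avoid allylic strain, so iodomethane should enter anti to it (ester enolate alkylation) and place the C4 methyl trans and the ester cis to the chain; buffered fluoride then removes both silyl groups and returns the ketone without epimerising C5.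

Step 6
Reactants: 9 methyl (1S,2S)-2-[(2Z)-4-hydroxybut-2-en-1-yl]-1-methyl-3-oxocyclohexane-1-carboxylate; 10 tert-butyl 2-(bromomethyl)prop-2-enoate
Product: 12 tert-butyl 2-{[(1S,5S,8S)-8-[(2Z)-4-hydroxybut-2-en-1-yl]-1-methyl-7-oxo-6-oxabicyclo[3.2.1]octan-5-yl]methyl}prop-2-enoate, via hydroxy diester 11 (not isolated)
Conditions: Zn dust, THF/sat. aq NH4Cl, rt; then DBU (cat.), toluene, 60 °C
Reagents that add atoms: none
Why: In the favoured chair the C4 ester is axial and blocks axial approach to the C10 carbonyl, so the allylzinc reagent (Barbier allylation) should attack equatorially and give the axial C10 alkoxide cis to that ester; the alkoxide should then close the γ-lactone on the 1,3-diaxial methyl ester in preference to the hindered tert-butyl acrylate, which fixes the C10 configuration.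

Step 7
Reactants: 12 tert-butyl 2-{[(1S,5S,8S)-8-[(2Z)-4-hydroxybut-2-en-1-yl]-1-methyl-7-oxo-6-oxabicyclo[3.2.1]octan-5-yl]methyl}prop-2-enoate
Product: 13 tert-butyl 2-{[(1S,5S,8S)-1-methyl-7-oxo-8-[(2Z)-4-(2,2,2-trichloroethanimidoyloxy)but-2-en-1-yl]-6-oxabicyclo[3.2.1]octan-5-yl]methyl}prop-2-enoate
Conditions: Cl3CCN, DBU (cat.), CH2Cl2, 0 °C
Reagents that add atoms: trichloroacetonitrile ClC(Cl)(Cl)C#N
Why: Base-catalysed addition of the primary allylic alcohol to the electron-poor nitrile (trichloroacetimidate formation) should be fast at 0 °C and leaves the lactone, the acrylate and the Z alkene unchanged.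

Step 8
Reactants: 13 tert-butyl 2-{[(1S,5S,8S)-1-methyl-7-oxo-8-[(2Z)-4-(2,2,2-trichloroethanimidoyloxy)but-2-en-1-yl]-6-oxabicyclo[3.2.1]octan-5-yl]methyl}prop-2-enoate
Product: 14 tert-butyl 2-{[(1S,5S,8S)-8-[(2R)-2-acetoxybut-3-en-1-yl]-1-methyl-7-oxo-6-oxabicyclo[3.2.1]octan-5-yl]methyl}prop-2-enoate
Conditions: [Pd(μ-OAc){(η5-C5H3(4-i-Pr-oxazolin-2-yl))Co(η4-C4Ph4)}]2, (Rp,S) (1 mol %), AcOH (3 equiv), CH2Cl2, rt
Reagents that add atoms: acetic acid CC(=O)O
Why: The chiral palladacycle binds the imidate nitrogen and the Z alkene, and acetate should attack the activated alkene anti to palladium with loss of trichloroacetamide (enantioselective SN2′ allylic esterification of a Z-allylic trichloroacetimidate), so the C7 acetate stereocentre (R) is set by the catalyst and the terminal vinyl group for the metathesis appears in the same step.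

Step 9
Reactants: 14 tert-butyl 2-{[(1S,5S,8S)-8-[(2R)-2-acetoxybut-3-en-1-yl]-1-methyl-7-oxo-6-oxabicyclo[3.2.1]octan-5-yl]methyl}prop-2-enoate
Product: 15 tricyclic tert-butyl ester (4S,5S,7R,10S): ring A with the C19–O–C10 lactone, cycloheptene ring B with C8=C9, acetate on C7, CO2t-Bu on C9
Conditions: second-generation Grubbs catalyst RuCl2(=CHPh)(PCy3)(H2IMes) (5 mol %), toluene (0.005 M), 80 °C
Reagents that add atoms: none
Why: The two chains sit on adjacent equatorial positions of ring A, so ring-closing metathesis between the terminal vinyl group and the 1,1-disubstituted acrylate should close the seven-membered ring B with loss of ethene and give the trisubstituted C8=C9 enoate without touching a stereocentre.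

Step 10
Reactants: 15 tricyclic tert-butyl ester
Product: 16 tricyclic carboxylic acid (4S,5S,7R,10S): as 15 with CO2H on C9
Conditions: CF3CO2H/CH2Cl2 (1:4), 0 °C
Reagents that add atoms: none
Why: Acidolysis of the tert-butyl ester (loss of 2-methylpropene) should be faster than ionisation of the electron-poor allylic acetate or of the bridged lactone, whose cation can only re-close.

Step 11
Reactants: 16 tricyclic carboxylic acid
Product: 18 tricyclic diazomethyl ketone (4S,5S,7R,10S): as 16 with C(=O)CHN2 on C9, via acid chloride 17 (not isolated)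
Conditions: (COCl)2, DMF (cat.), CH2Cl2, 0 °C; then CH2N2 (excess), Et2O, 0 °C
Reagents that add atoms: oxalyl chloride ClC(=O)C(=O)Cl (chlorine of 17 only); diazomethane C=[N+]=[N-]
Why: Acylation of diazomethane by the acid chloride (first stage of the Arndt–Eistert sequence) should be much faster than dipolar cycloaddition to the hindered trisubstituted alkene, and excess diazomethane removes the HCl so that no amine base can form a ketene from the acid chloride.

Step 12
Reactants: 19 3-methylbut-1-yne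
Product: 21 triisopropyl[(3-methylbut-1-yn-1-yl)oxy]silane, via lithium ynolate 20 (not isolated)
Conditions: n-BuLi, THF, −78 °C; LiOOt-Bu (from t-BuOOH and LiN(SiMe3)2), −78 → 0 °C; then i-Pr3SiOSO2CF3, −78 °C
Reagents that add atoms: n-butyllithium [Li]CCCC (lithium of 20 only); tert-butyl hydroperoxide CC(C)(C)OO; triisopropylsilyl trifluoromethanesulfonate CC(C)[Si](C(C)C)(C(C)C)OS(=O)(=O)C(F)(F)F
Why: Oxidation of the lithium acetylide by lithium tert-butyl peroxide should give the ynolate, which the hard, bulky silyl triflate silylates on oxygen (ynolate O-silylation) to give the siloxyalkyne.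

Step 13
Reactants: 18 tricyclic diazomethyl ketone; 21 triisopropyl[(3-methylbut-1-yn-1-yl)oxy]silane
Product: 25 tetracyclic phenol (4S,5S,7R,10S): aromatic ring C with OH on C14, isopropyl on C13, OSi(i-Pr)3 on C12, H on C11, via vinylketene 22 (not isolated), via vinylcyclobutenone 23 (not isolated), via dienylketene 24 (not isolated)
Conditions: 21 (1.5 equiv), ClCH2CH2Cl, hν (300 nm), rt; then 80 °C in the dark
Reagents that add atoms: none
Why: Irradiation expels N2 from 18 and the cycloheptenyl group migrates (photochemical Wolff rearrangement) to give vinylketene 22, whose ketene carbon (future C14) is attacked by the nucleophilic isopropyl-bearing carbon of 21 in a regiospecific [2+2] cycloaddition to give vinylcyclobutenone 23, a four-membered ring absent from the target that exists only to join C13 to C14 and C11 to C12. Heating opens 23 by 4π-electrocyclic cleavage to dienylketene 24, and ring C then closes by a 6π-electrocyclisation of the ketene carbon C14 onto C8 of the ring B alkene, followed by tautomerisation of the cyclohexadienone to phenol 25. The closest known reaction type is the Danheiser benzannulation of α′-diazo enones with siloxyalkynes. No stereocentre is created, and C7 keeps its configuration because its C–O bond is not part of the pericyclic array. The selectivity needed is regiochemical (isopropyl next to C14–OH, silyloxy next to C11–H); it is secured by the polarisation of the ynol ether and by the fact that only C8 can reach the ketene carbon, and the free C11–H para to the phenol is what allows the later oxidation to the quinone.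

Step 14
Reactants: 25 tetracyclic phenol
Product: 27 7α-acetoxy-6,7-dihydroicetexone (4S,5S,7R,10S), via silyloxyquinone 26 (not isolated)
Conditions: (KSO3)2NO, KH2PO4, acetone/H2O, 0 °C → rt; then 0.5 M HCl, THF, 0 °C
Reagents that add atoms: potassium nitrosodisulfonate [K+].[K+].[O]N(S(=O)(=O)[O-])S(=O)(=O)[O-]
Why: The 2,6-disubstituted phenol with a free para position should be oxidised to the para-quinone at C11 (Teuber oxidation), after which the vinylogous silyl ester at C12 hydrolyses under mild acid to the hydroxyquinone while the C7 acetate, now on an electron-poor ring, and the lactone are retained.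

**Compound list**

1 | cis-but-2-ene-1,4-diol | OC/C=C\CO | starting material
2 | (2Z)-4-[(tert-butyldimethylsilyl)oxy]but-2-en-1-ol | CC(C)(C)[Si](C)(C)OC/C=C\CO | intermediate
3 | (2Z)-1-bromo-4-[(tert-butyldimethylsilyl)oxy]but-2-ene | CC(C)(C)[Si](C)(C)OC/C=C\CBr | intermediate
4 | methyl 3-oxocyclohex-1-ene-1-carboxylate | COC(=O)C1=CC(=O)CCC1 | starting material
5 | methyl (1R)-3-[(diethoxymethylsilyl)oxy]cyclohex-2-ene-1-carboxylate | COC(=O)[C@@H]1CCCC(O[Si](C)(OCC)OCC)=C1 | intermediate
6 | methyl (1R,2S)-2-[(2Z)-4-[(tert-butyldimethylsilyl)oxy]but-2-en-1-yl]-3-oxocyclohexane-1-carboxylate | CC(C)(C)[Si](C)(C)OC/C=C\C[C@@H]1C(=O)CCC[C@H]1C(=O)OC | intermediate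
7 | methyl (1R,2S)-3-[(tert-butyldimethylsilyl)oxy]-2-[(2Z)-4-[(tert-butyldimethylsilyl)oxy]but-2-en-1-yl]cyclohex-3-ene-1-carboxylate | CC(C)(C)[Si](C)(C)OC/C=C\C[C@@H]1C(O[Si](C)(C)C(C)(C)C)=CCC[C@H]1C(=O)OC | intermediate
8 | methyl (1S,2S)-3-[(tert-butyldimethylsilyl)oxy]-2-[(2Z)-4-[(tert-butyldimethylsilyl)oxy]but-2-en-1-yl]-1-methylcyclohex-3-ene-1-carboxylate | CC(C)(C)[Si](C)(C)OC/C=C\C[C@@H]1C(O[Si](C)(C)C(C)(C)C)=CCC[C@]1(C)C(=O)OC | intermediate
9 | methyl (1S,2S)-2-[(2Z)-4-hydroxybut-2-en-1-yl]-1-methyl-3-oxocyclohexane-1-carboxylate | OC/C=C\C[C@@H]1C(=O)CCC[C@]1(C)C(=O)OC | intermediate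
10 | tert-butyl 2-(bromomethyl)prop-2-enoate | C=C(CBr)C(=O)OC(C)(C)C | starting material
11 | methyl (1S,2S,3S)-3-{2-[(tert-butoxy)carbonyl]prop-2-en-1-yl}-3-hydroxy-2-[(2Z)-4-hydroxybut-2-en-1-yl]-1-methylcyclohexane-1-carboxylate | OC/C=C\C[C@@H]1[C@@](O)(CC(=C)C(=O)OC(C)(C)C)CCC[C@]1(C)C(=O)OC | intermediate
12 | tert-butyl 2-{[(1S,5S,8S)-8-[(2Z)-4-hydroxybut-2-en-1-yl]-1-methyl-7-oxo-6-oxabicyclo[3.2.1]octan-5-yl]methyl}prop-2-enoate | OC/C=C\C[C@@H]2[C@]3(CCC[C@]2(C)C(=O)O3)CC(=C)C(=O)OC(C)(C)C | intermediate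
13 | tert-butyl 2-{[(1S,5S,8S)-1-methyl-7-oxo-8-[(2Z)-4-(2,2,2-trichloroethanimidoyloxy)but-2-en-1-yl]-6-oxabicyclo[3.2.1]octan-5-yl]methyl}prop-2-enoate | ClC(Cl)(Cl)C(=N)OC/C=C\C[C@@H]2[C@]3(CCC[C@]2(C)C(=O)O3)CC(=C)C(=O)OC(C)(C)C | intermediate
14 | tert-butyl 2-{[(1S,5S,8S)-8-[(2R)-2-acetoxybut-3-en-1-yl]-1-methyl-7-oxo-6-oxabicyclo[3.2.1]octan-5-yl]methyl}prop-2-enoate | CC(=O)O[C@@H](C=C)C[C@@H]2[C@]3(CCC[C@]2(C)C(=O)O3)CC(=C)C(=O)OC(C)(C)C | intermediate
15 | tricyclic tert-butyl ester (4S,5S,7R,10S): lactone-bridged ring A, ring B with C8=C9, 7-OAc, CO2t-Bu on C9 | CC(=O)O[C@@H]1C[C@@H]2[C@]3(CCC[C@]2(C)C(=O)O3)CC(C(=O)OC(C)(C)C)=C1 | intermediate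
16 | tricyclic carboxylic acid (4S,5S,7R,10S): as 15 with CO2H on C9 | CC(=O)O[C@@H]1C[C@@H]2[C@]3(CCC[C@]2(C)C(=O)O3)CC(C(=O)O)=C1 | intermediate
17 | tricyclic acid chloride (4S,5S,7R,10S): as 15 with COCl on C9 | CC(=O)O[C@@H]1C[C@@H]2[C@]3(CCC[C@]2(C)C(=O)O3)CC(C(=O)Cl)=C1 | intermediate
18 | tricyclic diazomethyl ketone (4S,5S,7R,10S): as 15 with C(=O)CHN2 on C9 | CC(=O)O[C@@H]1C[C@@H]2[C@]3(CCC[C@]2(C)C(=O)O3)CC(C(=O)C=[N+]=[N-])=C1 | intermediate
19 | 3-methylbut-1-yne | CC(C)C#C | starting material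
20 | lithium 3-methylbut-1-yn-1-olate | CC(C)C#C[O-].[Li+] | intermediate
21 | triisopropyl[(3-methylbut-1-yn-1-yl)oxy]silane | CC(C)C#CO[Si](C(C)C)(C(C)C)C(C)C | intermediate
22 | vinylketene (4S,5S,7R,10S): as 15 with CH=C=O on C9 | CC(=O)O[C@@H]1C[C@@H]2[C@]3(CCC[C@]2(C)C(=O)O3)CC(C=C=O)=C1 | intermediate
23 | vinylcyclobutenone: C9 carries a 2-isopropyl-3-(triisopropylsilyloxy)-4-oxocyclobut-2-en-1-yl group (new ring carbon unassigned) | CC(=O)O[C@@H]1C[C@@H]2[C@]3(CCC[C@]2(C)C(=O)O3)CC(C4C(=O)C(C(C)C)=C4O[Si](C(C)C)(C(C)C)C(C)C)=C1 | intermediate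
24 | dienylketene: C9 carries CH=C(OSi(i-Pr)3)–C(i-Pr)=C=O | CC(=O)O[C@@H]1C[C@@H]2[C@]3(CCC[C@]2(C)C(=O)O3)CC(C=C(O[Si](C(C)C)(C(C)C)C(C)C)C(C(C)C)=C=O)=C1 | intermediate
25 | tetracyclic phenol (4S,5S,7R,10S): 14-OH, 13-isopropyl, 12-OSi(i-Pr)3, 11-H, 7-OAc | CC(=O)O[C@@H]1C[C@@H]2[C@]3(CCC[C@]2(C)C(=O)O3)Cc2cc(O[Si](C(C)C)(C(C)C)C(C)C)c(C(C)C)c(O)c21 | intermediate
26 | 12-O-triisopropylsilyl ether of the target quinone | CC(=O)O[C@@H]1C[C@@H]2[C@]3(CCC[C@]2(C)C(=O)O3)CC2=C1C(=O)C(C(C)C)=C(O[Si](C(C)C)(C(C)C)C(C)C)C2=O | intermediate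
27 | 7α-acetoxy-6,7-dihydroicetexone (4S,5S,7R,10S) | CC(=O)O[C@@H]1C[C@@H]2[C@]3(CCC[C@]2(C)C(=O)O3)CC2=C1C(=O)C(C(C)C)=C(O)C2=O | target

**Count and risks**

Total step count: 14. Longest linear sequence: 13 steps (steps 1 to 11, then 13 and 14).

Step 13. The phenol is an electron-rich o-hydroxybenzylic acetate, so acetic acid may be lost through an o-quinone methide while light or heat is still applied, and the Wolff rearrangement of the enone-type diazo ketone may be slow. The fallback carries the C7 oxygen through ring C formation as a silyl ether, a much poorer leaving group, and puts the acetate on at the quinone level. It sets out from acid 16 and comes back at 27.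
- K2CO3 in MeOH removes the acetate to give the hydroxy acid F1.
- t-BuMe2SiOSO2CF3 with 2,6-lutidine gives the silyl ether silyl ester F2.
- (COCl)2 with catalytic DMF turns the silyl ester directly into the acid chloride F3, and CH2N2 gives the diazo ketone F4.
- Irradiation with 21 and heating, by the same cascade through vinylketene F5, vinylcyclobutenone F6 and dienylketene F7, gives the phenol F8.
- (KSO3)2NO gives the bis-silyl quinone F9, which loses the enol silyl group on aqueous work-up to give the hydroxyquinone silyl ether F10.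
- Ac2O with catalytic Cu(OTf)2 exchanges the C7 silyl ether for acetate and also acetylates the acidic quinone hydroxyl to give the diacetate F11; NaHCO3 in MeOH cleaves only the vinylogous anhydride acetate.

Step 3. Hydride may be delivered to the carbon β to the ester instead of β to the ketone, the enantioselectivity on this doubly activated alkene may be low, and O-alkylation may compete. The fallback uses bromide 3 with a chiral-pool keto ester in place of 4 and comes back at 6.
- Commercial methyl (1R)-3-oxocyclohexane-1-carboxylate F12 is converted with LiN(i-Pr)2 and Me3SiCl into the less substituted enol ether, methyl (1R)-3-[(trimethylsilyl)oxy]cyclohex-3-ene-1-carboxylate F13. Any regioisomeric enol ether leads back to enone 4 and is separated.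
- Pd(OAc)2 (Saegusa–Ito oxidation) gives the enone F14.
- Its kinetic α′-enolate (LiN(i-Pr)2, −78 °C) is alkylated with 3 trans to the ester to give the alkylated enone F15.
- Li[HB(s-Bu)3] reduces the enone C=C by conjugate addition and gives 6.

Step 8. The SN2′ acetoxylation may show poor enantioselectivity or a poor branched-to-linear ratio on this substrate, and [3,3] rearrangement of the imidate to the allylic trichloroacetamide may compete. The fallback sets out from alcohol 12 and comes back at 14.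
- Sharpless asymmetric epoxidation (Ti(Oi-Pr)4, L-(+)-diethyl tartrate, t-BuOOH, 4 Å sieves, −20 °C) should give the cis-epoxy alcohol F16.
- I2, PPh3 and imidazole give the epoxy iodide F17.
- Zn in ethanol opens the epoxide reductively, with the C7–O bond kept, to the (R)-allylic alcohol F18.
- Ac2O with DMAP and pyridine gives 14.

**Further compounds**

F1 | step 13 | tricyclic hydroxy acid (4S,5S,7R,10S): as 16 with 7-OH | O[C@@H]1C[C@@H]2[C@]3(CCC[C@]2(C)C(=O)O3)CC(C(=O)O)=C1
F2 | step 13 | 7-O-tert-butyldimethylsilyl ether tert-butyldimethylsilyl ester of F1 | CC(C)(C)[Si](C)(C)O[C@@H]1C[C@@H]2[C@]3(CCC[C@]2(C)C(=O)O3)CC(C(=O)O[Si](C)(C)C(C)(C)C)=C1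
F3 | step 13 | 7-silyloxy acid chloride | CC(C)(C)[Si](C)(C)O[C@@H]1C[C@@H]2[C@]3(CCC[C@]2(C)C(=O)O3)CC(C(=O)Cl)=C1
F4 | step 13 | 7-silyloxy diazomethyl ketone | CC(C)(C)[Si](C)(C)O[C@@H]1C[C@@H]2[C@]3(CCC[C@]2(C)C(=O)O3)CC(C(=O)C=[N+]=[N-])=C1
F5 | step 13 | 7-silyloxy vinylketene | CC(C)(C)[Si](C)(C)O[C@@H]1C[C@@H]2[C@]3(CCC[C@]2(C)C(=O)O3)CC(C=C=O)=C1
F6 | step 13 | 7-silyloxy vinylcyclobutenone | CC(C)(C)[Si](C)(C)O[C@@H]1C[C@@H]2[C@]3(CCC[C@]2(C)C(=O)O3)CC(C4C(=O)C(C(C)C)=C4O[Si](C(C)C)(C(C)C)C(C)C)=C1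
F7 | step 13 | 7-silyloxy dienylketene | CC(C)(C)[Si](C)(C)O[C@@H]1C[C@@H]2[C@]3(CCC[C@]2(C)C(=O)O3)CC(C=C(O[Si](C(C)C)(C(C)C)C(C)C)C(C(C)C)=C=O)=C1
F8 | step 13 | 7-silyloxy tetracyclic phenol | CC(C)(C)[Si](C)(C)O[C@@H]1C[C@@H]2[C@]3(CCC[C@]2(C)C(=O)O3)Cc2cc(O[Si](C(C)C)(C(C)C)C(C)C)c(C(C)C)c(O)c21
F9 | step 13 | 7-O-tert-butyldimethylsilyl 12-O-triisopropylsilyl quinone | CC(C)(C)[Si](C)(C)O[C@@H]1C[C@@H]2[C@]3(CCC[C@]2(C)C(=O)O3)CC2=C1C(=O)C(C(C)C)=C(O[Si](C(C)C)(C(C)C)C(C)C)C2=O
F10 | step 13 | 7-O-tert-butyldimethylsilyl hydroxyquinone | CC(C)(C)[Si](C)(C)O[C@@H]1C[C@@H]2[C@]3(CCC[C@]2(C)C(=O)O3)CC2=C1C(=O)C(C(C)C)=C(O)C2=O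
F11 | step 13 | 7,12-diacetate of the quinone | CC(=O)O[C@@H]1C[C@@H]2[C@]3(CCC[C@]2(C)C(=O)O3)CC2=C1C(=O)C(C(C)C)=C(OC(C)=O)C2=O
F12 | step 3 | methyl (1R)-3-oxocyclohexane-1-carboxylate | COC(=O)[C@@H]1CCCC(=O)C1
F13 | step 3 | methyl (1R)-3-[(trimethylsilyl)oxy]cyclohex-3-ene-1-carboxylate | COC(=O)[C@@H]1CCC=C(O[Si](C)(C)C)C1
F14 | step 3 | methyl (1R)-5-oxocyclohex-3-ene-1-carboxylate | COC(=O)[C@@H]1CC=CC(=O)C1
F15 | step 3 | methyl (1R,6S)-6-[(2Z)-4-[(tert-butyldimethylsilyl)oxy]but-2-en-1-yl]-5-oxocyclohex-3-ene-1-carboxylate | CC(C)(C)[Si](C)(C)OC/C=C\C[C@@H]1C(=O)C=CC[C@H]1C(=O)OC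
F16 | step 8 | cis-epoxy alcohol of 12 (epoxide carbons: S at the carbon bearing CH2OH, R at C7) | OC[C@@H]1O[C@@H]1C[C@@H]2[C@]3(CCC[C@]2(C)C(=O)O3)CC(=C)C(=O)OC(C)(C)C
F17 | step 8 | cis-epoxy iodide from F16 | IC[C@@H]1O[C@@H]1C[C@@H]2[C@]3(CCC[C@]2(C)C(=O)O3)CC(=C)C(=O)OC(C)(C)C
F18 | step 8 | tert-butyl 2-{[(1S,5S,8S)-8-[(2R)-2-hydroxybut-3-en-1-yl]-1-methyl-7-oxo-6-oxabicyclo[3.2.1]octan-5-yl]methyl}prop-2-enoate | O[C@@H](C=C)C[C@@H]2[C@]3(CCC[C@]2(C)C(=O)O3)CC(=C)C(=O)OC(C)(C)C
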